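**Assumption (remark on the chemistry):** The target is a planar, achiral flavone with no stereocentre and no hindered axis, so "single enantiomer" places no demand and no step sets or endangers configuration. Compounds 1, 4 and 7 are taken as catalogue chemicals.

## Analysis of the target

Scaposin 10 is a flavone: benzo ring A (C4a, C5, C6, C7, C8, C8a) is fused to pyran-4-one ring C (O1, C2, C3, C4), which carries aryl ring B on C2. Because there is no stereogenic element, the whole problem is constitutional. Ring A is hexasubstituted and bears five contiguous oxygens in alternating states: O1 on C8a, 5-OH, 6-OMe, 7-OH, 8-OMe. Ring B repeats the theme with 3'-OH next to 4'-OMe and 5'-OMe, so eight oxygens exist in three states (ring ether, free OH, methyl ether). Apart from the chelated C5 position, a methyl ether on these rings cannot be cleaved selectively in the presence of the others, so every oxygen has to arrive in its final state or under a group other than methyl. The sensitive groups are the three free phenols on electron-rich rings (air oxidation under base) and the pyranone, whose C2 is open to hydroxide or alkoxide (ring opening, retro-Claisen cleavage). The hard part is ring A, since no commercial arene shows the alternating pattern together with a carbon at C4a. The feature the route is built on: C6, C7, C8 and C4a–C4 form a 4-hydroxy-3,5-dimethoxybenzoyl unit, and the two oxygens it lacks (on C5 and on C8a) sit on the two positions ortho to C4a, related by a local mirror through C7 and C4a. The bonds O1–C8a and C5–O are therefore equivalent in the ring-opened form and can be made by one reaction type in one operation.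

## Retrosynthetic reasoning

**10 to 9.** The three free phenols (5-OH, 7-OH, 3'-OH) are masked as benzyl ethers, so the three O–CH2Ph bonds are cut last. One hydrogenolysis then exposes all of them without touching any methyl ether, and no phenoxide is present in the metal-catalysed step.

**9 to 6 and 7 (key disconnection).** Two aryl C–O bonds of ring A are cut: O1–C8a, which opens ring C, and C5–O. The precursor is the open-chain 1,3-diketone 6, whose A ring carries two equivalent bromines ortho to the acyl carbon, plus benzyl alcohol 7. The cut is placed here, and not at O1–C2 as in the textbook route, because the two ortho oxygens are exactly what no cheap arene provides. Placing both in the key step reduces ring A to a symmetric dibromide of a commodity ketone. The forward reaction must join the distal enolate oxygen of 6 to one C–Br carbon (closing the pyranone) and couple 7 at the other. Since the two bromides are equivalent, neither the order nor the site of the first event matters.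

**6 to 3 and 5.** The C2–C3 bond is cut (crossed Claisen condensation) between the methyl ketone 3 and the non-enolisable ester 5. This places the carbonyl that becomes C4 on ring A and the carbon that becomes C2 on ring B, and joins the two halves in one step.

**3 to 2 to 1.** The two C–Br bonds are cut back to the only two free ring positions of 2, each ortho to one OMe and para to the other, so bromination has no regiochemical choice. 2 is the benzyl ether of acetosyringone 1, which already holds C4a, C4, C3, both A-ring methyl ethers and the 7-oxygen.

**5 to 4.** The O–benzyl bond is cut; 4 already has the B-ring pattern with the 3-OH free and the 4- and 5-oxygens methylated, so ring B needs no selective methylation or demethylation.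

## Alternatives that were turned down

**Alternative 1:** (textbook) Cut O1–C2 and C2–C3, i.e. the Baker–Venkataraman sequence. The ketone 1-[2,4-bis(benzyloxy)-6-hydroxy-3,5-dimethoxyphenyl]ethan-1-one A1 would be O-acylated with 3-(benzyloxy)-4,5-dimethoxybenzoyl chloride A2 to the aryl ester A3. Base-induced 1,5-acyl shift would give the diketone A4, and acid cyclodehydration would give 9. It was turned down because all five A-ring oxygens must be installed and differentiated into three states before the first bond of ring C is made. Even from 3, A1 needs a separate double hydroxylation and a mono-benzylation, and then three more steps lead to 9, against two steps from 3 in the chosen route. A2 costs two further steps from 5. The route also handles an oxidisable polyphenolic ketone throughout.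

**Alternative 2:** Cut C4a–C4, C4–C3 and O1–C2, i.e. a three-component carbonylative Sonogashira annulation. The symmetric iodide 2-iodo-4,6-dimethoxybenzene-1,3,5-triyl triacetate A5, carbon monoxide and the alkyne 5-ethynyl-2,3-dimethoxyphenyl acetate A6 would be joined by Pd in a secondary amine; aminolysis of the acetates in the same flask would give 10. The disconnection is attractive, but the cost moves into the precursors. A5 is at least five steps from any commercial arene (protection, two C–Br bonds, two C–O bonds, iodination, acetylation) and A6 needs two or three. Oxidative addition at a C–I bond flanked by two oxygens on a very electron-rich ring is slow and competes with protodeiodination. The liberated phenoxides and the amine compete with the alkyne for the acyl–Pd species, and 5-exo closure (aurone) competes with 6-endo closure. The total would be about nine steps against six.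

**Alternative 3:** Cut C6–O and C8–O on a finished flavone (late-stage oxygenation). 2-[3-(Benzyloxy)-4,5-dimethoxyphenyl]-5,7-dihydroxy-4H-chromen-4-one A7, built by the textbook sequence from a phloroglucinol-type ketone, would be dibrominated to the 6,8-dibromide A8. Copper-mediated double methoxylation would give A9, the 3'-O-benzyl ether of 10, and debenzylation would finish. It was turned down for three reasons. Bromination must discriminate C6 and C8 from C3 of the enone and from C2' and C6' of the activated B ring. The double methoxylation has to occur on a bis-phenoxide of extreme electron density, where reductive loss of one bromine gives mono-methoxy products of nearly identical polarity. And the skeleton is still assembled by the textbook route, so the key step only adjusts substituents, at about seven steps.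

Key step: step 5

## Route

**Step 1**
Reactants: 1 acetosyringone, 1-(4-hydroxy-3,5-dimethoxyphenyl)ethan-1-one
Product: 2 1-[4-(benzyloxy)-3,5-dimethoxyphenyl]ethan-1-one
Conditions: BnBr (1.2 equiv), K2CO3, DMF, 60 °C
Reagents that add atoms: benzyl bromide, BrCc1ccccc1
Why: Williamson ether synthesis on the only acidic OH; the phenol is flanked by two OMe groups but is para to the acetyl group, hence acidic, and should alkylate cleanly in DMF. Benzyl is chosen because it survives NBS, NaH and the copper step and leaves by hydrogenolysis.

**Step 2**
Reactants: 2 1-[4-(benzyloxy)-3,5-dimethoxyphenyl]ethan-1-one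
Product: 3 1-[4-(benzyloxy)-2,6-dibromo-3,5-dimethoxyphenyl]ethan-1-one
Conditions: NBS (2.2 equiv), MeCN, 0 to 50 °C, dark
Reagents that add atoms: N-bromosuccinimide, O=C1CCC(=O)N1Br
Why: Electrophilic aromatic bromination; C2 and C6 are the only free ring positions and each is ortho to one OMe and para to the other, so regiochemistry is fixed by the substrate. Acid-free NBS in a polar solvent in the dark favours the ionic ring reaction over enol bromination of the acetyl group and over benzylic radical bromination.

**Step 3**
Reactants: 4 methyl 3-hydroxy-4,5-dimethoxybenzoate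
Product: 5 methyl 3-(benzyloxy)-4,5-dimethoxybenzoate
Conditions: BnBr (1.2 equiv), K2CO3, DMF, 60 °C
Reagents that add atoms: benzyl bromide, BrCc1ccccc1
Why: Williamson ether synthesis; the ester is inert to carbonate, and masking the B-ring phenol removes the one O-nucleophile that would otherwise compete in the copper-catalysed key step.

**Step 4**
Reactants: 3 1-[4-(benzyloxy)-2,6-dibromo-3,5-dimethoxyphenyl]ethan-1-one; 5 methyl 3-(benzyloxy)-4,5-dimethoxybenzoate
Product: 6 1-[4-(benzyloxy)-2,6-dibromo-3,5-dimethoxyphenyl]-3-[3-(benzyloxy)-4,5-dimethoxyphenyl]propane-1,3-dione (expected mainly as the chelated enol)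
Conditions: NaH (3 equiv), THF, 0 to 65 °C; then 1 M HCl
Reagents that add atoms: none
Why: Crossed Claisen condensation of a methyl ketone enolate with a non-enolisable aryl ester, driven by irreversible deprotonation of the product diketone. The carbonyl of 3 is shielded by two ortho bromines, which suppresses self-aldol, and the fully substituted A ring has no ring hydrogen, so neither aryne formation nor halogen migration can occur under base.

**Step 5**
Reactants: 6 1-[4-(benzyloxy)-2,6-dibromo-3,5-dimethoxyphenyl]-3-[3-(benzyloxy)-4,5-dimethoxyphenyl]propane-1,3-dione; 7 benzyl alcohol (3 equiv)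
Product: 9 5,7-bis(benzyloxy)-2-[3-(benzyloxy)-4,5-dimethoxyphenyl]-6,8-dimethoxy-4H-chromen-4-one, via 5-bromoflavone 8 (not isolated)
Conditions: CuI (20 mol%), 3,4,7,8-tetramethyl-1,10-phenanthroline (40 mol%), Cs2CO3 (3 equiv), toluene, 80 then 110 °C, Ar
Reagents that add atoms: none
Why: An Ullmann-type copper-catalysed C–O coupling is run twice in one flask on a precursor whose two C–Br bonds are equivalent. The caesium diketonate of 6 binds Cu(I); oxidative addition into either C–Br bond ortho to the acyl carbon and C–O reductive elimination from the aryl–copper enolate join the distal enolate oxygen (on the carbon bearing ring B) to C8a and close the pyran-4-one ring, the closest known reaction type being the copper-catalysed intramolecular enolate O-arylation of 1-(2-bromoaryl)-1,3-diketones to flavones. This is a six-membered ring closure by ipso substitution at an aromatic carbon with the breaking C–Br bond exocyclic; the proximal oxygen or C3 could only form four-membered rings, so O- versus C-arylation and regiochemistry are fixed by geometry. In 8 the remaining bromine sits on C5, peri to the C4 carbonyl, which can hold copper next to the C–Br bond as in ortho-carbonyl-assisted Ullmann substitutions; coupling with 7 under the same catalyst (copper-catalysed etherification of aryl bromides with primary alcohols) makes the C5–O bond. No stereocentre is formed. The step needs chemoselectivity only in the sense that both bromides end as C–O bonds; the order is free, because etherification first followed by ring closure at the other bromide gives the same 9. Intermolecular enolate C-arylation is disfavoured by the two ortho substituents at every C–Br carbon, and the phenols that could act as rival O-nucleophiles are benzylated. The diketonate belongs to the ligand class (β-diketones) known to accelerate copper C–O coupling, so the substrate should not poison the catalyst.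

**Step 6**
Reactants: 9 5,7-bis(benzyloxy)-2-[3-(benzyloxy)-4,5-dimethoxyphenyl]-6,8-dimethoxy-4H-chromen-4-one
Product: 10 scaposin, 5,7-dihydroxy-2-(3-hydroxy-4,5-dimethoxyphenyl)-6,8-dimethoxy-4H-chromen-4-one
Conditions: H2 (1 atm), 10% Pd/C, EtOAc–MeOH, rt
Reagents that add atoms: none
Why: Catalytic hydrogenolysis of three aryl benzyl ethers; the methyl ethers are inert and the cross-conjugated C2=C3 bond of a flavone is normally untouched at 1 atm and room temperature. The 5-O-benzyl group peri to the carbonyl is the most labile and the 7-O-benzyl group the slowest.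

## Compound list

1 | acetosyringone, 1-(4-hydroxy-3,5-dimethoxyphenyl)ethan-1-one (achiral) | CC(=O)c1cc(OC)c(O)c(OC)c1 | starting material
2 | 1-[4-(benzyloxy)-3,5-dimethoxyphenyl]ethan-1-one (achiral) | CC(=O)c1cc(OC)c(OCc2ccccc2)c(OC)c1 | intermediate
3 | 1-[4-(benzyloxy)-2,6-dibromo-3,5-dimethoxyphenyl]ethan-1-one (achiral) | CC(=O)c1c(Br)c(OC)c(OCc2ccccc2)c(OC)c1Br | intermediate
4 | methyl 3-hydroxy-4,5-dimethoxybenzoate (achiral) | COC(=O)c1cc(O)c(OC)c(OC)c1 | starting material
5 | methyl 3-(benzyloxy)-4,5-dimethoxybenzoate (achiral) | COC(=O)c1cc(OCc2ccccc2)c(OC)c(OC)c1 | intermediate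
6 | 1-[4-(benzyloxy)-2,6-dibromo-3,5-dimethoxyphenyl]-3-[3-(benzyloxy)-4,5-dimethoxyphenyl]propane-1,3-dione (achiral; drawn as diketone) | O=C(CC(=O)c1cc(OCc2ccccc2)c(OC)c(OC)c1)c1c(Br)c(OC)c(OCc2ccccc2)c(OC)c1Br | intermediate
7 | benzyl alcohol | OCc1ccccc1 | starting material
8 | 7-(benzyloxy)-2-[3-(benzyloxy)-4,5-dimethoxyphenyl]-5-bromo-6,8-dimethoxy-4H-chromen-4-one (achiral) | COc1cc(-c2cc(=O)c3c(Br)c(OC)c(OCc4ccccc4)c(OC)c3o2)cc(OCc2ccccc2)c1OC | intermediate (not isolated)
9 | 5,7-bis(benzyloxy)-2-[3-(benzyloxy)-4,5-dimethoxyphenyl]-6,8-dimethoxy-4H-chromen-4-one (achiral) | COc1cc(-c2cc(=O)c3c(OCc4ccccc4)c(OC)c(OCc4ccccc4)c(OC)c3o2)cc(OCc2ccccc2)c1OC | intermediate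
10 | scaposin, 5,7-dihydroxy-2-(3-hydroxy-4,5-dimethoxyphenyl)-6,8-dimethoxy-4H-chromen-4-one (achiral) | COc1cc(-c2cc(=O)c3c(O)c(OC)c(O)c(OC)c3o2)cc(O)c1OC | target

## Step count and risk

Total step count: 6. Longest linear sequence: 5 steps (1 to 2 to 3 to 6 to 9 to 10); step 3 is the one-step side branch.

**Step 5 (key step).** Three processes are most likely to go wrong.
- After ring closure, the C5 bromine may be lost by reduction (hydride transfer from a copper benzyloxide) instead of forming the C–O bond.
- The second coupling may be slow, because C5 is flanked by the C4 carbonyl and the 6-OMe group.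
- Benzyloxide may attack C2 of the pyranone or a carbonyl of the diketonate, leading to ring opening and retro-Claisen cleavage of the C2–C3 bond.

The fallback gives up aryl C–O ring closure and returns to ring closure by condensation at O1–C2. It sets out from 3 and comes back to the route at 10. Copper/oxalamide-catalysed double hydroxylation of 3 with LiOH in DMSO–water, assisted by the ortho acyl group, should give 1-[4-(benzyloxy)-2,6-dihydroxy-3,5-dimethoxyphenyl]ethan-1-one F1. Claisen condensation of its polyanion with 5 (NaH, THF, reflux) should give 1-[4-(benzyloxy)-2,6-dihydroxy-3,5-dimethoxyphenyl]-3-[3-(benzyloxy)-4,5-dimethoxyphenyl]propane-1,3-dione F2. Acid cyclodehydration (p-TsOH, toluene, 80 °C) onto either of the two equivalent hydroxyls should give 7-(benzyloxy)-2-[3-(benzyloxy)-4,5-dimethoxyphenyl]-5-hydroxy-6,8-dimethoxy-4H-chromen-4-one F3. Hydrogenolysis under the conditions of step 6 then gives 10.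

**Step 2.** Bromination of the acetyl methyl group through the enol may compete once traces of HBr accumulate, and the second ring bromination may be sluggish on a ring already deactivated by the acyl group and the first bromine. The fallback removes the enolisable, deactivating carbonyl during the substitution. It sets out from 2 and comes back at 3. NaBH4 reduction gives 1-[4-(benzyloxy)-3,5-dimethoxyphenyl]ethan-1-ol F4 (racemic). Ring dibromination with NBS in MeCN, on the now more nucleophilic ring, gives 1-[4-(benzyloxy)-2,6-dibromo-3,5-dimethoxyphenyl]ethan-1-ol F5 (racemic). Dess–Martin oxidation returns 3 and erases the stereocentre.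

**Step 4.** Acylation may be incomplete because the electron-rich ester 5 is a weak electrophile, and methoxide may reverse the condensation at reflux. The fallback forms the C2–C3 bond by aldol addition at the aldehyde oxidation level. It sets out from 5 (with 3) and comes back at 6. LiAlH4 reduction of 5 gives [3-(benzyloxy)-4,5-dimethoxyphenyl]methanol F6, and MnO2 oxidation gives 3-(benzyloxy)-4,5-dimethoxybenzaldehyde F7. Addition of the lithium enolate of 3 (LiHMDS, THF, −78 °C) gives 1-[4-(benzyloxy)-2,6-dibromo-3,5-dimethoxyphenyl]-3-[3-(benzyloxy)-4,5-dimethoxyphenyl]-3-hydroxypropan-1-one F8 (racemic). Dess–Martin oxidation gives 6.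

**Step 6.** Over-reduction of the C2=C3 bond may compete with slow cleavage of the 7-O-benzyl ether, which is flanked by two methoxy groups, and the free polyphenol may oxidise in air during work-up. The fallback replaces hydrogenolysis by Lewis-acid debenzylation. It sets out from 9 and arrives directly at 10 using BCl3 with pentamethylbenzene as cation scavenger (CH2Cl2, −78 °C), conditions under which aryl methyl ethers should persist. It makes no new compound (entry F0).

## Further compounds

F1 | step 5 | 1-[4-(benzyloxy)-2,6-dihydroxy-3,5-dimethoxyphenyl]ethan-1-one | CC(=O)c1c(O)c(OC)c(OCc2ccccc2)c(OC)c1O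
F2 | step 5 | 1-[4-(benzyloxy)-2,6-dihydroxy-3,5-dimethoxyphenyl]-3-[3-(benzyloxy)-4,5-dimethoxyphenyl]propane-1,3-dione | O=C(CC(=O)c1cc(OCc2ccccc2)c(OC)c(OC)c1)c1c(O)c(OC)c(OCc2ccccc2)c(OC)c1O
F3 | step 5 | 7-(benzyloxy)-2-[3-(benzyloxy)-4,5-dimethoxyphenyl]-5-hydroxy-6,8-dimethoxy-4H-chromen-4-one | COc1cc(-c2cc(=O)c3c(O)c(OC)c(OCc4ccccc4)c(OC)c3o2)cc(OCc2ccccc2)c1OC
F4 | step 2 | 1-[4-(benzyloxy)-3,5-dimethoxyphenyl]ethan-1-ol (racemic) | CC(O)c1cc(OC)c(OCc2ccccc2)c(OC)c1
F5 | step 2 | 1-[4-(benzyloxy)-2,6-dibromo-3,5-dimethoxyphenyl]ethan-1-ol (racemic) | CC(O)c1c(Br)c(OC)c(OCc2ccccc2)c(OC)c1Br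
F6 | step 4 | [3-(benzyloxy)-4,5-dimethoxyphenyl]methanol | OCc1cc(OCc2ccccc2)c(OC)c(OC)c1
F7 | step 4 | 3-(benzyloxy)-4,5-dimethoxybenzaldehyde | O=Cc1cc(OCc2ccccc2)c(OC)c(OC)c1
F8 | step 4 | 1-[4-(benzyloxy)-2,6-dibromo-3,5-dimethoxyphenyl]-3-[3-(benzyloxy)-4,5-dimethoxyphenyl]-3-hydroxypropan-1-one (racemic) | O=C(CC(O)c1cc(OCc2ccccc2)c(OC)c(OC)c1)c1c(Br)c(OC)c(OCc2ccccc2)c(OC)c1Br
F0 | step 6 | none | none
A1 | alternative 1 | 1-[2,4-bis(benzyloxy)-6-hydroxy-3,5-dimethoxyphenyl]ethan-1-one | CC(=O)c1c(O)c(OC)c(OCc2ccccc2)c(OC)c1OCc1ccccc1
A2 | alternative 1 | 3-(benzyloxy)-4,5-dimethoxybenzoyl chloride | O=C(Cl)c1cc(OCc2ccccc2)c(OC)c(OC)c1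
A3 | alternative 1 | 2-acetyl-3,5-bis(benzyloxy)-4,6-dimethoxyphenyl 3-(benzyloxy)-4,5-dimethoxybenzoate | CC(=O)c1c(OC(=O)c2cc(OCc3ccccc3)c(OC)c(OC)c2)c(OC)c(OCc2ccccc2)c(OC)c1OCc1ccccc1
A4 | alternative 1 | 1-[2,4-bis(benzyloxy)-6-hydroxy-3,5-dimethoxyphenyl]-3-[3-(benzyloxy)-4,5-dimethoxyphenyl]propane-1,3-dione | O=C(CC(=O)c1cc(OCc2ccccc2)c(OC)c(OC)c1)c1c(O)c(OC)c(OCc2ccccc2)c(OC)c1OCc1ccccc1
A5 | alternative 2 | 2-iodo-4,6-dimethoxybenzene-1,3,5-triyl triacetate | CC(=O)Oc1c(I)c(OC(C)=O)c(OC)c(OC(C)=O)c1OC
A6 | alternative 2 | 5-ethynyl-2,3-dimethoxyphenyl acetate | CC(=O)Oc1cc(C#C)cc(OC)c1OC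
A7 | alternative 3 | 2-[3-(benzyloxy)-4,5-dimethoxyphenyl]-5,7-dihydroxy-4H-chromen-4-one | COc1cc(-c2cc(=O)c3c(O)cc(O)cc3o2)cc(OCc2ccccc2)c1OC
A8 | alternative 3 | 2-[3-(benzyloxy)-4,5-dimethoxyphenyl]-6,8-dibromo-5,7-dihydroxy-4H-chromen-4-one | COc1cc(-c2cc(=O)c3c(O)c(Br)c(O)c(Br)c3o2)cc(OCc2ccccc2)c1OC
A9 | alternative 3 | 2-[3-(benzyloxy)-4,5-dimethoxyphenyl]-5,7-dihydroxy-6,8-dimethoxy-4H-chromen-4-one | COc1cc(-c2cc(=O)c3c(O)c(OC)c(O)c(OC)c3o2)cc(OCc2ccccc2)c1OC
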